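**Plan**

1. Feature used: in each of the three arylglycerol units, C8 carries an aryl ether oxygen (the 4-O of a syringyl ring of the furofuran, or of guaiacyl ring B) and the C9H2OH group, and C7 is a carbinol on a guaiacyl ring. Each unit is therefore an α-aryloxy-β-hydroxy acid at the alcohol level, and its C7–C8 bond is the retron of a glycolate aldol between an aryloxyacetyl imide and a non-enolisable aryl aldehyde.
2. Cuts: first C7–C8 of the middle threo (7R,8R) unit B, which divides the pentamer into aldehyde 15 (ring B carrying erythro unit A) and imide 29 (furofuran whose second syringyl oxygen carries erythro unit C). Then C7–C8 of units A and C in the same way, and the three ArO–CH2 bonds back to phenols and 4-benzyl-3-(chloroacetyl)oxazolidin-2-ones.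
3. Forward: isoeugenol (propenyl = latent CHO) → unit A → 15; (−)-syringaresinol → monoallyl ether → unit C → allyl exchanged for the glycolyl imide → 29; union of 29 with 15, reduction of the auxiliary, global desilylation. No ring is formed; both furan rings come intact in 16.
4. Stereochemistry: the four furofuran centres come from (−)-syringaresinol. Each C7/C8 pair comes from an auxiliary-controlled Evans syn-aldol ((S)-auxiliary → 7R,8R; (R)-auxiliary → 7S,8S). The two erythro units (A: 7R,8S; C: 7S,8R) follow by Mitsunobu inversion at C7 of the threo adducts.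

Key step: step 18

Remark on the chemistry: (−)-syringaresinol (7R,7'R,8S,8'S) and both enantiomers of 4-benzyl-3-(chloroacetyl)oxazolidin-2-one are taken as purchasable single enantiomers; the units are called A (on ring B), B (middle) and C (on the second syringyl ring), with lignan locants 7, 8, 9.

**Route**

Step 1
Reactants: 1 vanillin
Product: 2 3-methoxy-4-(triisopropylsilyloxy)benzaldehyde
Conditions: TIPSCl, imidazole, DMF, rt
Reagents that add atoms: triisopropylsilyl chloride, CC(C)[Si](Cl)(C(C)C)C(C)C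
Why: Imidazole-promoted silylation masks the phenol of the aldehyde partner as a base-stable, fluoride-labile aryl TIPS ether; no stereocentre is involved.

Step 2
Reactants: 3 (E)-isoeugenol; 4 (R)-4-benzyl-3-(chloroacetyl)oxazolidin-2-one
Product: 5 (R)-4-benzyl-3-{[2-methoxy-4-((E)-prop-1-enyl)phenoxy]acetyl}oxazolidin-2-one
Conditions: K2CO3, NaI (cat.), acetone, reflux
Reagents that add atoms: none
Why: Williamson ether synthesis with iodide catalysis places the aryloxyacetyl (glycolate) donor directly on the Evans auxiliary, while the propenyl group serves as a latent formyl group that is inert in the following steps.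

Step 3
Reactants: 5 (R)-4-benzyl-3-{[2-methoxy-4-((E)-prop-1-enyl)phenoxy]acetyl}oxazolidin-2-one; 2 3-methoxy-4-(triisopropylsilyloxy)benzaldehyde
Product: 8 (R)-4-benzyl-3-[(2R,3S)-3-hydroxy-2-[2-methoxy-4-((E)-prop-1-enyl)phenoxy]-3-(3-methoxy-4-triisopropylsilyloxyphenyl)propanoyl]oxazolidin-2-one (syn adduct), via Z-dibutylboron enolate 6 (not isolated), via dibutylboron aldolate 7 (not isolated)
Conditions: Bu2BOTf, iPr2NEt, CH2Cl2, −78 → 0 °C; then 2, −78 → 0 °C; pH 7 buffer, MeOH, 30% H2O2, 0 °C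
Reagents that add atoms: none
Why: Evans boron syn-aldol: the Z(O)-enolate adds through a chair Zimmerman–Traxler transition state on the enolate face left open by the (R)-benzyl auxiliary, which should set C8 and C7 as the (2R,3S) syn pair, i.e. the threo (7S,8S) unit.

Step 4
Reactants: 8 syn-aldol adduct
Product: 9 (1S,2S)-2-[2-methoxy-4-((E)-prop-1-enyl)phenoxy]-1-(3-methoxy-4-triisopropylsilyloxyphenyl)propane-1,3-diol (threo)
Conditions: LiBH4, THF/MeOH, 0 °C
Reagents that add atoms: none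
Why: Reductive cleavage of the N-acyloxazolidinone by hydride attack at the exocyclic carbonyl turns C9 into the primary alcohol without touching C7, C8, the aryl silyl ether or the alkene.

Step 5
Reactants: 9 threo diol
Product: 10 (1S,2S)-3-(tert-butyldimethylsilyloxy)-2-[2-methoxy-4-((E)-prop-1-enyl)phenoxy]-1-(3-methoxy-4-triisopropylsilyloxyphenyl)propan-1-ol
Conditions: TBSCl (1.1 equiv), imidazole, CH2Cl2, 0 °C
Reagents that add atoms: tert-butyldimethylsilyl chloride, CC(C)(C)[Si](C)(C)Cl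
Why: Chemoselective silylation, because the unhindered primary 9-OH should react much faster with TBSCl/imidazole than the flanked benzylic 7-OH.

Step 6
Reactants: 10 threo 9-O-TBS alcohol
Product: 12 (1R,2S)-3-(tert-butyldimethylsilyloxy)-2-[2-methoxy-4-((E)-prop-1-enyl)phenoxy]-1-(3-methoxy-4-triisopropylsilyloxyphenyl)propan-1-ol (erythro), via inverted 4-nitrobenzoate 11 (not isolated)
Conditions: PPh3, DIAD, 4-nitrobenzoic acid, THF, 0 °C → rt; then K2CO3, MeOH, 0 °C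
Reagents that add atoms: 4-nitrobenzoic acid, OC(=O)c1ccc(cc1)[N+](=O)[O-] (one carboxyl oxygen becomes the new C7 oxygen)
Why: Mitsunobu reaction, in which SN2 displacement of the alkoxyphosphonium ion by 4-nitrobenzoate inverts C7 (7S → 7R, threo → erythro) and in-situ methanolysis of the activated ester frees the inverted alcohol.

Step 7
Reactants: 12 erythro 9-O-TBS alcohol
Product: 13 (1R,2S)-1,3-bis(tert-butyldimethylsilyloxy)-2-[2-methoxy-4-((E)-prop-1-enyl)phenoxy]-1-(3-methoxy-4-triisopropylsilyloxyphenyl)propane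
Conditions: TBSOTf, 2,6-lutidine, CH2Cl2, −78 → 0 °C
Reagents that add atoms: tert-butyldimethylsilyl triflate, CC(C)(C)[Si](C)(C)OS(=O)(=O)C(F)(F)F
Why: Silyl triflate/lutidine silylation caps the hindered benzylic alcohol so that no free hydroxyl meets the boron enolate in the fragment union.

Step 8
Reactants: 13 bis-TBS propenyl arene
Product: 15 4-{[(1R,2S)-1,3-bis(tert-butyldimethylsilyloxy)-1-(3-methoxy-4-triisopropylsilyloxyphenyl)propan-2-yl]oxy}-3-methoxybenzaldehyde, via vicinal diol 14 (not isolated)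
Conditions: OsO4 (cat.), NaIO4, 2,6-lutidine, dioxane/H2O, rt
Reagents that add atoms: osmium tetroxide, O=[Os](=O)(=O)=O; sodium periodate (reoxidant and source of the oxygen), [Na+].[O-][I](=O)(=O)=O
Why: Lemieux–Johnson oxidation, in which OsO4 dihydroxylates the only alkene and periodate cleaves the diol to unmask the aryl aldehyde, with lutidine keeping the medium neutral for the silyl ethers.

Step 9
Reactants: 16 (−)-syringaresinol
Product: 17 4-O-allyl-(−)-syringaresinol (monoallyl ether)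
Conditions: allyl bromide (1.0 equiv), K2CO3, DMF, rt
Reagents that add atoms: allyl bromide, C=CCBr
Why: Williamson monoallylation of the C2-symmetric diphenol is statistical, but the two phenols are homotopic, so only one monoether can form and unreacted 16 is recycled.

Step 10
Reactants: 17 4-O-allyl-(−)-syringaresinol; 18 (S)-4-benzyl-3-(chloroacetyl)oxazolidin-2-one
Product: 19 4-O-allyl-4'-O-{2-[(S)-4-benzyl-2-oxooxazolidin-3-yl]-2-oxoethyl}-(−)-syringaresinol
Conditions: K2CO3, NaI (cat.), acetone, reflux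
Reagents that add atoms: none
Why: Williamson etherification of the remaining 2,6-dimethoxyphenoxide with the α-chloro imide (Finkelstein catalysis) attaches the glycolate donor that carries the (S)-auxiliary.

Step 11
Reactants: 19 allyl-protected glycolyl imide; 2 3-methoxy-4-(triisopropylsilyloxy)benzaldehyde
Product: 22 4-O-allyl-4'-O-[(2S,3R)-1-((S)-4-benzyl-2-oxooxazolidin-3-yl)-3-hydroxy-3-(3-methoxy-4-triisopropylsilyloxyphenyl)-1-oxopropan-2-yl]-(−)-syringaresinol (syn adduct), via Z-dibutylboron enolate 20 (not isolated), via dibutylboron aldolate 21 (not isolated)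
Conditions: Bu2BOTf, iPr2NEt, CH2Cl2, −78 → 0 °C; then 2, −78 → 0 °C; pH 7 buffer, MeOH, 30% H2O2, 0 °C
Reagents that add atoms: none
Why: Evans boron syn-aldol through the Z-enolate and a chair Zimmerman–Traxler transition state, in which the (S)-auxiliary should direct the aldehyde to the face that gives the (2S,3R) adduct, i.e. the threo (7R,8R) unit.

Step 12
Reactants: 22 syn-aldol adduct
Product: 23 4-O-allyl-4'-O-[(1R,2R)-1,3-dihydroxy-1-(3-methoxy-4-triisopropylsilyloxyphenyl)propan-2-yl]-(−)-syringaresinol (threo diol)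
Conditions: LiBH4, THF/MeOH, 0 °C
Reagents that add atoms: none
Why: LiBH4 reductive removal of the auxiliary gives the 1,3-diol, the allyl ether, the furofuran ethers and the aryl silyl ether being inert to borohydride.

Step 13
Reactants: 23 threo diol
Product: 24 4-O-allyl-4'-O-[(1R,2R)-3-(tert-butyldimethylsilyloxy)-1-hydroxy-1-(3-methoxy-4-triisopropylsilyloxyphenyl)propan-2-yl]-(−)-syringaresinol
Conditions: TBSCl (1.1 equiv), imidazole, CH2Cl2, 0 °C
Reagents that add atoms: tert-butyldimethylsilyl chloride, CC(C)(C)[Si](C)(C)Cl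
Why: Selective silylation of the primary alcohol leaves the benzylic 7-OH as the only free hydroxyl for the inversion.

Step 14
Reactants: 24 threo 9-O-TBS alcohol
Product: 26 4-O-allyl-4'-O-[(1S,2R)-3-(tert-butyldimethylsilyloxy)-1-hydroxy-1-(3-methoxy-4-triisopropylsilyloxyphenyl)propan-2-yl]-(−)-syringaresinol (erythro), via inverted 4-nitrobenzoate 25 (not isolated)
Conditions: PPh3, DIAD, 4-nitrobenzoic acid, THF, 0 °C → rt; then K2CO3, MeOH, 0 °C
Reagents that add atoms: 4-nitrobenzoic acid, OC(=O)c1ccc(cc1)[N+](=O)[O-] (one carboxyl oxygen becomes the new C7 oxygen)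
Why: Mitsunobu inversion at C7 (SN2 by 4-nitrobenzoate, 7R → 7S) converts the threo into the erythro unit, and brief cold methanolysis should cleave the activated ester without touching the aryl TIPS ether.

Step 15
Reactants: 26 erythro 9-O-TBS alcohol
Product: 27 4-O-allyl-4'-O-[(1S,2R)-1,3-bis(tert-butyldimethylsilyloxy)-1-(3-methoxy-4-triisopropylsilyloxyphenyl)propan-2-yl]-(−)-syringaresinol
Conditions: TBSOTf, 2,6-lutidine, CH2Cl2, −78 → 0 °C
Reagents that add atoms: tert-butyldimethylsilyl triflate, CC(C)(C)[Si](C)(C)OS(=O)(=O)C(F)(F)F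
Why: Silyl triflate silylation of the hindered benzylic alcohol completes a uniformly fluoride-labile protection of unit C.

Step 16
Reactants: 27 allyl ether carrying protected unit C
Product: 28 4-O-[(1S,2R)-1,3-bis(tert-butyldimethylsilyloxy)-1-(3-methoxy-4-triisopropylsilyloxyphenyl)propan-2-yl]-(−)-syringaresinol (free syringyl phenol)
Conditions: Pd(PPh3)4 (cat.), morpholine, THF, rt
Reagents that add atoms: none
Why: Pd(0)-catalysed deallylation (Tsuji–Trost type), in which oxidative addition to the allyl aryl ether gives a π-allyl complex that morpholine traps, should release the phenol under neutral conditions that spare all silyl ethers.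

Step 17
Reactants: 28 syringyl phenol carrying protected unit C; 18 (S)-4-benzyl-3-(chloroacetyl)oxazolidin-2-one
Product: 29 4-O-{2-[(S)-4-benzyl-2-oxooxazolidin-3-yl]-2-oxoethyl}-4'-O-[(1S,2R)-1,3-bis(tert-butyldimethylsilyloxy)-1-(3-methoxy-4-triisopropylsilyloxyphenyl)propan-2-yl]-(−)-syringaresinol
Conditions: K2CO3, NaI (cat.), acetone, 50 °C
Reagents that add atoms: none
Why: Williamson etherification of the liberated syringyl phenoxide with the α-chloro imide gives the second glycolate donor on a half that already holds the furofuran and the complete erythro unit C.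

Step 18
Reactants: 29 glycolyl imide (furofuran half with unit C); 15 aldehyde (ring B with unit A)
Product: 32 fully assembled syn-aldol adduct with (2S,3R) configuration at the new centres and the (S)-auxiliary on C9 of unit B, via Z-dibutylboron enolate 30 (not isolated), via dibutylboron aldolate 31 (not isolated)
Conditions: Bu2BOTf (1.2 equiv), iPr2NEt (1.4 equiv), CH2Cl2, −78 → 0 °C; then 15, −78 → 0 °C; pH 7 buffer, MeOH, 30% H2O2, 0 °C
Reagents that add atoms: none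
Why: Evans boron aldol: Bu2BOTf/iPr2NEt soft-enolises the only acidic C–H of 29 (the imide CH2 attached to the aryl ether oxygen of the syringyl ring) to the Z(O)-enolate 30, which adds to the non-enolisable aldehyde 15 through a closed chair Zimmerman–Traxler transition state to give aldolate 31, released by oxidative work-up. The closest known reaction type is the Evans syn-aldol of N-(aryloxyacetyl)oxazolidinones with alkoxybenzaldehydes used for single-enantiomer 8-O-4' dimers, here applied to two large partners. No ring is closed. The configuration at C8 (2S in the imide, 8R after reduction) is controlled by the (S)-benzyl auxiliary, whose dipole-opposed conformation leaves one enolate face open, and that at C7 (R) follows from the Z-enolate geometry in the chair (syn = threo). The step needs chemoselectivity and reagent control: every hydroxyl of both partners is a silyl ether so that boron binds only the imide, the aldehyde has no α-hydrogen, and the existing stereocentres of 15 and 29 lie far from the reacting carbons, so the auxiliary alone should decide the facial sense. In one operation it forms the central C7–C8 bond, sets the only threo pair of the molecule in the absolute sense and completes the carbon skeleton.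

Step 19
Reactants: 32 assembled aldol adduct
Product: 33 target carrying four TBS ethers (7-O and 9-O of units A and C) and two aryl TIPS ethers (middle unit as the free 7R,8R diol)
Conditions: LiBH4, THF/MeOH, 0 °C
Reagents that add atoms: none
Why: Reductive cleavage of the imide with LiBH4 delivers C9 of the middle unit as CH2OH and returns the auxiliary without affecting any stereocentre.

Step 20
Reactants: 33 hexasilyl ether
Product: 34 CNP0316493.1 (target)
Conditions: TBAF, AcOH, THF, 0 °C → rt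
Reagents that add atoms: none
Why: Fluoride-mediated global desilylation, buffered with acetic acid so that the liberated p-hydroxybenzyl alcohols do not eliminate to quinone methides, should remove four TBS and two TIPS groups without the acid that would epimerise the benzylic centres.

**Compound list**

1 | vanillin (4-hydroxy-3-methoxybenzaldehyde) | COc1cc(C=O)ccc1O | starting material
2 | 3-methoxy-4-(triisopropylsilyloxy)benzaldehyde | COc1cc(C=O)ccc1O[Si](C(C)C)(C(C)C)C(C)C | intermediate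
3 | (E)-isoeugenol, 2-methoxy-4-[(E)-prop-1-enyl]phenol | C/C=C/c1ccc(O)c(OC)c1 | starting material
4 | (R)-4-benzyl-3-(chloroacetyl)oxazolidin-2-one | O=C(CCl)N1[C@H](Cc2ccccc2)COC1=O | starting material
5 | (R)-4-benzyl-3-{[2-methoxy-4-((E)-prop-1-enyl)phenoxy]acetyl}oxazolidin-2-one | C/C=C/c1ccc(OCC(=O)N2[C@H](Cc3ccccc3)COC2=O)c(OC)c1 | intermediate
6 | Z-dibutylboron enolate of 5 (not isolated) | C/C=C/c1ccc(O/C=C(\OB(CCCC)CCCC)N2[C@H](Cc3ccccc3)COC2=O)c(OC)c1 | intermediate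
7 | dibutylboron aldolate of 8 (not isolated) | COc1cc([C@H](OB(CCCC)CCCC)[C@H](C(=O)N2[C@H](Cc3ccccc3)COC2=O)Oc2ccc(/C=C/C)cc2OC)ccc1O[Si](C(C)C)(C(C)C)C(C)C | intermediate
8 | (R)-4-benzyl-3-[(2R,3S)-3-hydroxy-2-[2-methoxy-4-((E)-prop-1-enyl)phenoxy]-3-(3-methoxy-4-triisopropylsilyloxyphenyl)propanoyl]oxazolidin-2-one | COc1cc([C@H](O)[C@H](C(=O)N2[C@H](Cc3ccccc3)COC2=O)Oc2ccc(/C=C/C)cc2OC)ccc1O[Si](C(C)C)(C(C)C)C(C)C | intermediate
9 | (1S,2S)-2-[2-methoxy-4-((E)-prop-1-enyl)phenoxy]-1-(3-methoxy-4-triisopropylsilyloxyphenyl)propane-1,3-diol (threo) | COc1cc([C@H](O)[C@H](CO)Oc2ccc(/C=C/C)cc2OC)ccc1O[Si](C(C)C)(C(C)C)C(C)C | intermediate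
10 | (1S,2S)-3-(tert-butyldimethylsilyloxy)-2-[2-methoxy-4-((E)-prop-1-enyl)phenoxy]-1-(3-methoxy-4-triisopropylsilyloxyphenyl)propan-1-ol | COc1cc([C@H](O)[C@H](CO[Si](C)(C)C(C)(C)C)Oc2ccc(/C=C/C)cc2OC)ccc1O[Si](C(C)C)(C(C)C)C(C)C | intermediate
11 | (1R,2S)-3-(tert-butyldimethylsilyloxy)-2-[2-methoxy-4-((E)-prop-1-enyl)phenoxy]-1-(3-methoxy-4-triisopropylsilyloxyphenyl)propyl 4-nitrobenzoate (not isolated) | COc1cc([C@@H](OC(=O)c2ccc(cc2)[N+](=O)[O-])[C@H](CO[Si](C)(C)C(C)(C)C)Oc2ccc(/C=C/C)cc2OC)ccc1O[Si](C(C)C)(C(C)C)C(C)C | intermediate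
12 | (1R,2S)-3-(tert-butyldimethylsilyloxy)-2-[2-methoxy-4-((E)-prop-1-enyl)phenoxy]-1-(3-methoxy-4-triisopropylsilyloxyphenyl)propan-1-ol (erythro) | COc1cc([C@@H](O)[C@H](CO[Si](C)(C)C(C)(C)C)Oc2ccc(/C=C/C)cc2OC)ccc1O[Si](C(C)C)(C(C)C)C(C)C | intermediate
13 | (1R,2S)-1,3-bis(tert-butyldimethylsilyloxy)-2-[2-methoxy-4-((E)-prop-1-enyl)phenoxy]-1-(3-methoxy-4-triisopropylsilyloxyphenyl)propane | COc1cc([C@@H](O[Si](C)(C)C(C)(C)C)[C@H](CO[Si](C)(C)C(C)(C)C)Oc2ccc(/C=C/C)cc2OC)ccc1O[Si](C(C)C)(C(C)C)C(C)C | intermediate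
14 | 1,2-dihydroxypropyl analogue of 13 (vicinal diol, mixture at the two new carbinols, not isolated) | COc1cc([C@@H](O[Si](C)(C)C(C)(C)C)[C@H](CO[Si](C)(C)C(C)(C)C)Oc2ccc(C(O)C(C)O)cc2OC)ccc1O[Si](C(C)C)(C(C)C)C(C)C | intermediate
15 | 4-{[(1R,2S)-1,3-bis(tert-butyldimethylsilyloxy)-1-(3-methoxy-4-triisopropylsilyloxyphenyl)propan-2-yl]oxy}-3-methoxybenzaldehyde | COc1cc([C@@H](O[Si](C)(C)C(C)(C)C)[C@H](CO[Si](C)(C)C(C)(C)C)Oc2ccc(C=O)cc2OC)ccc1O[Si](C(C)C)(C(C)C)C(C)C | intermediate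
16 | (−)-syringaresinol, 4,4'-[(1R,3aS,4R,6aS)-tetrahydro-1H,3H-furo[3,4-c]furan-1,4-diyl]bis(2,6-dimethoxyphenol) | COc1cc(cc(OC)c1O)[C@@H]1OC[C@@H]2[C@H]1CO[C@H]2c1cc(OC)c(O)c(OC)c1 | starting material
17 | 4-O-allyl-(−)-syringaresinol | COc1cc(cc(OC)c1OCC=C)[C@@H]1OC[C@@H]2[C@H]1CO[C@H]2c1cc(OC)c(O)c(OC)c1 | intermediate
18 | (S)-4-benzyl-3-(chloroacetyl)oxazolidin-2-one | O=C(CCl)N1[C@@H](Cc2ccccc2)COC1=O | starting material
19 | 4-O-allyl-4'-O-{2-[(S)-4-benzyl-2-oxooxazolidin-3-yl]-2-oxoethyl}-(−)-syringaresinol | COc1cc(cc(OC)c1OCC=C)[C@@H]1OC[C@@H]2[C@H]1CO[C@H]2c1cc(OC)c(OCC(=O)N2[C@@H](Cc3ccccc3)COC2=O)c(OC)c1 | intermediate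
20 | Z-dibutylboron enolate of 19 (not isolated) | COc1cc(cc(OC)c1OCC=C)[C@@H]1OC[C@@H]2[C@H]1CO[C@H]2c1cc(OC)c(O/C=C(\OB(CCCC)CCCC)N2[C@@H](Cc3ccccc3)COC2=O)c(OC)c1 | intermediate
21 | dibutylboron aldolate of 22 (not isolated) | COc1cc(cc(OC)c1OCC=C)[C@@H]1OC[C@@H]2[C@H]1CO[C@H]2c1cc(OC)c(O[C@H](C(=O)N2[C@@H](Cc3ccccc3)COC2=O)[C@H](OB(CCCC)CCCC)c2ccc(O[Si](C(C)C)(C(C)C)C(C)C)c(OC)c2)c(OC)c1 | intermediate
22 | 4-O-allyl-4'-O-[(2S,3R)-1-((S)-4-benzyl-2-oxooxazolidin-3-yl)-3-hydroxy-3-(3-methoxy-4-triisopropylsilyloxyphenyl)-1-oxopropan-2-yl]-(−)-syringaresinol | COc1cc(cc(OC)c1OCC=C)[C@@H]1OC[C@@H]2[C@H]1CO[C@H]2c1cc(OC)c(O[C@H](C(=O)N2[C@@H](Cc3ccccc3)COC2=O)[C@H](O)c2ccc(O[Si](C(C)C)(C(C)C)C(C)C)c(OC)c2)c(OC)c1 | intermediate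
23 | 4-O-allyl-4'-O-[(1R,2R)-1,3-dihydroxy-1-(3-methoxy-4-triisopropylsilyloxyphenyl)propan-2-yl]-(−)-syringaresinol (threo) | COc1cc(cc(OC)c1OCC=C)[C@@H]1OC[C@@H]2[C@H]1CO[C@H]2c1cc(OC)c(O[C@H](CO)[C@H](O)c2ccc(O[Si](C(C)C)(C(C)C)C(C)C)c(OC)c2)c(OC)c1 | intermediate
24 | 4-O-allyl-4'-O-[(1R,2R)-3-(tert-butyldimethylsilyloxy)-1-hydroxy-1-(3-methoxy-4-triisopropylsilyloxyphenyl)propan-2-yl]-(−)-syringaresinol | COc1cc(cc(OC)c1OCC=C)[C@@H]1OC[C@@H]2[C@H]1CO[C@H]2c1cc(OC)c(O[C@H](CO[Si](C)(C)C(C)(C)C)[C@H](O)c2ccc(O[Si](C(C)C)(C(C)C)C(C)C)c(OC)c2)c(OC)c1 | intermediate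
25 | (1S,2R) 4-nitrobenzoate of inverted 24 (not isolated) | COc1cc(cc(OC)c1OCC=C)[C@@H]1OC[C@@H]2[C@H]1CO[C@H]2c1cc(OC)c(O[C@H](CO[Si](C)(C)C(C)(C)C)[C@@H](OC(=O)c2ccc(cc2)[N+](=O)[O-])c2ccc(O[Si](C(C)C)(C(C)C)C(C)C)c(OC)c2)c(OC)c1 | intermediate
26 | 4-O-allyl-4'-O-[(1S,2R)-3-(tert-butyldimethylsilyloxy)-1-hydroxy-1-(3-methoxy-4-triisopropylsilyloxyphenyl)propan-2-yl]-(−)-syringaresinol (erythro) | COc1cc(cc(OC)c1OCC=C)[C@@H]1OC[C@@H]2[C@H]1CO[C@H]2c1cc(OC)c(O[C@H](CO[Si](C)(C)C(C)(C)C)[C@@H](O)c2ccc(O[Si](C(C)C)(C(C)C)C(C)C)c(OC)c2)c(OC)c1 | intermediate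
27 | 4-O-allyl-4'-O-[(1S,2R)-1,3-bis(tert-butyldimethylsilyloxy)-1-(3-methoxy-4-triisopropylsilyloxyphenyl)propan-2-yl]-(−)-syringaresinol | COc1cc(cc(OC)c1OCC=C)[C@@H]1OC[C@@H]2[C@H]1CO[C@H]2c1cc(OC)c(O[C@H](CO[Si](C)(C)C(C)(C)C)[C@@H](O[Si](C)(C)C(C)(C)C)c2ccc(O[Si](C(C)C)(C(C)C)C(C)C)c(OC)c2)c(OC)c1 | intermediate
28 | 4-O-[(1S,2R)-1,3-bis(tert-butyldimethylsilyloxy)-1-(3-methoxy-4-triisopropylsilyloxyphenyl)propan-2-yl]-(−)-syringaresinol (one free syringyl phenol) | COc1cc(cc(OC)c1O)[C@@H]1OC[C@@H]2[C@H]1CO[C@H]2c1cc(OC)c(O[C@H](CO[Si](C)(C)C(C)(C)C)[C@@H](O[Si](C)(C)C(C)(C)C)c2ccc(O[Si](C(C)C)(C(C)C)C(C)C)c(OC)c2)c(OC)c1 | intermediate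
29 | (S)-4-benzyl-3-(aryloxyacetyl)oxazolidin-2-one of phenol 28 (glycolyl imide) | COc1cc(cc(OC)c1OCC(=O)N1[C@@H](Cc2ccccc2)COC1=O)[C@@H]1OC[C@@H]2[C@H]1CO[C@H]2c1cc(OC)c(O[C@H](CO[Si](C)(C)C(C)(C)C)[C@@H](O[Si](C)(C)C(C)(C)C)c2ccc(O[Si](C(C)C)(C(C)C)C(C)C)c(OC)c2)c(OC)c1 | intermediate
30 | Z-dibutylboron enolate of 29 (not isolated) | COc1cc(cc(OC)c1O/C=C(\OB(CCCC)CCCC)N1[C@@H](Cc2ccccc2)COC1=O)[C@@H]1OC[C@@H]2[C@H]1CO[C@H]2c1cc(OC)c(O[C@H](CO[Si](C)(C)C(C)(C)C)[C@@H](O[Si](C)(C)C(C)(C)C)c2ccc(O[Si](C(C)C)(C(C)C)C(C)C)c(OC)c2)c(OC)c1 | intermediate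
31 | dibutylboron aldolate of 32 (not isolated) | COc1cc([C@@H](O[Si](C)(C)C(C)(C)C)[C@H](CO[Si](C)(C)C(C)(C)C)Oc2ccc([C@@H](OB(CCCC)CCCC)[C@@H](C(=O)N3[C@@H](Cc4ccccc4)COC3=O)Oc3c(OC)cc([C@@H]4OC[C@@H]5[C@H]4CO[C@H]5c4cc(OC)c(O[C@H](CO[Si](C)(C)C(C)(C)C)[C@@H](O[Si](C)(C)C(C)(C)C)c5ccc(O[Si](C(C)C)(C(C)C)C(C)C)c(OC)c5)c(OC)c4)cc3OC)cc2OC)ccc1O[Si](C(C)C)(C(C)C)C(C)C | intermediate
32 | assembled syn-aldol adduct: unit B as (2S,3R)-3-hydroxy-2-aryloxy-propanoyl (S)-4-benzyloxazolidin-2-one, units A and C as 7,9-bis-TBS ethers, both phenols as TIPS ethers | COc1cc([C@@H](O[Si](C)(C)C(C)(C)C)[C@H](CO[Si](C)(C)C(C)(C)C)Oc2ccc([C@@H](O)[C@@H](C(=O)N3[C@@H](Cc4ccccc4)COC3=O)Oc3c(OC)cc([C@@H]4OC[C@@H]5[C@H]4CO[C@H]5c4cc(OC)c(O[C@H](CO[Si](C)(C)C(C)(C)C)[C@@H](O[Si](C)(C)C(C)(C)C)c5ccc(O[Si](C(C)C)(C(C)C)C(C)C)c(OC)c5)c(OC)c4)cc3OC)cc2OC)ccc1O[Si](C(C)C)(C(C)C)C(C)C | intermediate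
33 | target as its hexasilyl ether: 7-O and 9-O of units A and C as TBS ethers, both phenols as TIPS ethers, unit B as the free (7R,8R) diol | COc1cc([C@@H](O[Si](C)(C)C(C)(C)C)[C@H](CO[Si](C)(C)C(C)(C)C)Oc2ccc([C@@H](O)[C@@H](CO)Oc3c(OC)cc([C@@H]4OC[C@@H]5[C@H]4CO[C@H]5c4cc(OC)c(O[C@H](CO[Si](C)(C)C(C)(C)C)[C@@H](O[Si](C)(C)C(C)(C)C)c5ccc(O[Si](C(C)C)(C(C)C)C(C)C)c(OC)c5)c(OC)c4)cc3OC)cc2OC)ccc1O[Si](C(C)C)(C(C)C)C(C)C | intermediate
34 | CNP0316493.1 | COc1cc([C@@H](O)[C@H](CO)Oc2ccc([C@@H](O)[C@@H](CO)Oc3c(OC)cc([C@@H]4OC[C@@H]5[C@H]4CO[C@H]5c4cc(OC)c(O[C@H](CO)[C@@H](O)c5ccc(O)c(OC)c5)c(OC)c4)cc3OC)cc2OC)ccc1O | target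

**Totals**

Total step count: 20.
Longest linear sequence: 12 steps (steps 9–20, from 16).

**Steps most likely to fail**

Step 18. The bimolecular union of two large, hindered partners may be slow, and during that time the boron triflate may ionise the benzylic furofuran C–O bonds or strip silyl groups; enolisation may also stay incomplete. The fallback separates bond formation from stereocontrol and sets out from phenol 28 and aldehyde 15. Alkylation of 28 with methyl bromoacetate (K2CO3, acetone) should give the methyl aryloxyacetate F1. LDA (THF, −78 °C) would convert it into its lithium enolate F2 (not isolated), whose addition to 15 should give the β-hydroxy ester F3 as a mixture at the two new centres. Dess–Martin oxidation would give the configurationally labile α-aryloxy β-keto ester F4. Noyori-type asymmetric transfer hydrogenation with dynamic kinetic resolution (RuCl(p-cymene)[(S,S)-TsDPEN], HCO2H/Et3N), with the catalyst enantiomer chosen to give 7R, should convert it into the syn (2S,3R) β-hydroxy ester F5. LiBH4 reduction of the ester would come back to the route at 33.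

Step 14. The activated, electron-rich benzylic oxyphosphonium ion may ionise before displacement, which erodes the inversion, or may eliminate, because the carbinol is flanked by the bulky 2,6-dimethoxyaryloxy group (the same hazard exists in step 6). The fallback sets out from 24. Dess–Martin periodinane (NaHCO3, CH2Cl2) should give the α-aryloxy aryl ketone F6. Chelation-controlled reduction with Zn(BH4)2 (Et2O, −30 °C), in which zinc bridges the carbonyl and the α-aryloxy oxygen and hydride enters from the side of the C8 hydrogen, should then give the erythro alcohol 26 directly, where it rejoins the route.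

Step 17. Acyl transfer from the imide to the hindered phenoxide, which cleaves the auxiliary, may compete with O-alkylation. The fallback builds the imide from the acid and sets out from 28. Alkylation with allyl bromoacetate (K2CO3, acetone) should give the allyl aryloxyacetate F7. Pd(PPh3)4/morpholine would free the aryloxyacetic acid F8. Pivaloyl chloride/Et3N (THF, −20 °C) would give the mixed pivalic anhydride F9 (not isolated), and N-acylation of lithiated (S)-4-benzyloxazolidin-2-one (n-BuLi, THF, −78 °C) would come back to the route at 29.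

Further compounds
F1 | step 18 | methyl aryloxyacetate of phenol 28 | COc1cc(cc(OC)c1OCC(=O)OC)[C@@H]1OC[C@@H]2[C@H]1CO[C@H]2c1cc(OC)c(O[C@H](CO[Si](C)(C)C(C)(C)C)[C@@H](O[Si](C)(C)C(C)(C)C)c2ccc(O[Si](C(C)C)(C(C)C)C(C)C)c(OC)c2)c(OC)c1
F2 | step 18 | lithium enolate of F1 (not isolated) | COc1cc(cc(OC)c1OC=C(O[Li])OC)[C@@H]1OC[C@@H]2[C@H]1CO[C@H]2c1cc(OC)c(O[C@H](CO[Si](C)(C)C(C)(C)C)[C@@H](O[Si](C)(C)C(C)(C)C)c2ccc(O[Si](C(C)C)(C(C)C)C(C)C)c(OC)c2)c(OC)c1
F3 | step 18 | methyl 3-hydroxy-2-aryloxy-3-arylpropanoate from F2 and 15 (mixture at C2 and C3) | COc1cc([C@@H](O[Si](C)(C)C(C)(C)C)[C@H](CO[Si](C)(C)C(C)(C)C)Oc2ccc(C(O)C(C(=O)OC)Oc3c(OC)cc([C@@H]4OC[C@@H]5[C@H]4CO[C@H]5c4cc(OC)c(O[C@H](CO[Si](C)(C)C(C)(C)C)[C@@H](O[Si](C)(C)C(C)(C)C)c5ccc(O[Si](C(C)C)(C(C)C)C(C)C)c(OC)c5)c(OC)c4)cc3OC)cc2OC)ccc1O[Si](C(C)C)(C(C)C)C(C)C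
F4 | step 18 | methyl 3-oxo-2-aryloxy-3-arylpropanoate (β-keto ester, C2 epimers interconverting) | COc1cc([C@@H](O[Si](C)(C)C(C)(C)C)[C@H](CO[Si](C)(C)C(C)(C)C)Oc2ccc(C(=O)C(C(=O)OC)Oc3c(OC)cc([C@@H]4OC[C@@H]5[C@H]4CO[C@H]5c4cc(OC)c(O[C@H](CO[Si](C)(C)C(C)(C)C)[C@@H](O[Si](C)(C)C(C)(C)C)c5ccc(O[Si](C(C)C)(C(C)C)C(C)C)c(OC)c5)c(OC)c4)cc3OC)cc2OC)ccc1O[Si](C(C)C)(C(C)C)C(C)C
F5 | step 18 | methyl (2S,3R)-3-hydroxy-2-aryloxy-3-arylpropanoate (syn) | COc1cc([C@@H](O[Si](C)(C)C(C)(C)C)[C@H](CO[Si](C)(C)C(C)(C)C)Oc2ccc([C@@H](O)[C@@H](C(=O)OC)Oc3c(OC)cc([C@@H]4OC[C@@H]5[C@H]4CO[C@H]5c4cc(OC)c(O[C@H](CO[Si](C)(C)C(C)(C)C)[C@@H](O[Si](C)(C)C(C)(C)C)c5ccc(O[Si](C(C)C)(C(C)C)C(C)C)c(OC)c5)c(OC)c4)cc3OC)cc2OC)ccc1O[Si](C(C)C)(C(C)C)C(C)C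
F6 | step 14 | (R)-3-(tert-butyldimethylsilyloxy)-2-aryloxy-1-(3-methoxy-4-triisopropylsilyloxyphenyl)propan-1-one, aryloxy = 4'-O of 17 | COc1cc(cc(OC)c1OCC=C)[C@@H]1OC[C@@H]2[C@H]1CO[C@H]2c1cc(OC)c(O[C@H](CO[Si](C)(C)C(C)(C)C)C(=O)c2ccc(O[Si](C(C)C)(C(C)C)C(C)C)c(OC)c2)c(OC)c1
F7 | step 17 | allyl aryloxyacetate of phenol 28 | COc1cc(cc(OC)c1OCC(=O)OCC=C)[C@@H]1OC[C@@H]2[C@H]1CO[C@H]2c1cc(OC)c(O[C@H](CO[Si](C)(C)C(C)(C)C)[C@@H](O[Si](C)(C)C(C)(C)C)c2ccc(O[Si](C(C)C)(C(C)C)C(C)C)c(OC)c2)c(OC)c1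
F8 | step 17 | aryloxyacetic acid of phenol 28 | COc1cc(cc(OC)c1OCC(=O)O)[C@@H]1OC[C@@H]2[C@H]1CO[C@H]2c1cc(OC)c(O[C@H](CO[Si](C)(C)C(C)(C)C)[C@@H](O[Si](C)(C)C(C)(C)C)c2ccc(O[Si](C(C)C)(C(C)C)C(C)C)c(OC)c2)c(OC)c1
F9 | step 17 | mixed pivalic anhydride of F8 (not isolated) | COc1cc(cc(OC)c1OCC(=O)OC(=O)C(C)(C)C)[C@@H]1OC[C@@H]2[C@H]1CO[C@H]2c1cc(OC)c(O[C@H](CO[Si](C)(C)C(C)(C)C)[C@@H](O[Si](C)(C)C(C)(C)C)c2ccc(O[Si](C(C)C)(C(C)C)C(C)C)c(OC)c2)c(OC)c1
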